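**Retrosynthetic overview**
1. The target is a (2R,4R)-2,4-cis-flavan. Ring A is the resorcinol-type benzo ring, ring C is O1–C2–C3–C4–C4a–C8a, ring B is the 4-hydroxyphenyl on C2, and ring D is the acylphloroglucinol on C4. The plan rests on C3 of ring C, an unsubstituted CH2 between the two aryl-bearing carbons C2 and C4. Removing it contracts ring C to the furan ring of a flat 2,3-diarylbenzofuran that already holds ring A, O1, ring B and ring D.
2. Last bonds made: five O–benzyl bonds cleaved by hydrogenolysis, the acyl–ring D bond (Friedel–Crafts), C4–H and C3–H (face-selective hydrogenation), and C2–H (enantioselective hydride transfer to the 4-arylflavylium ion).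
3. Key disconnection: C2–C3 and C3–C4 are made together. Chlorocarbene inserts CH into the furan C2=C3 bond, and the chlorocyclopropane opens to the flavylium ring.
4. Benzofuran: the C3–ring D bond comes from a Negishi coupling. The furan ring comes from an intramolecular Wittig reaction of a salicyl phosphonium salt with the ring B acid chloride.
5. Ring order: furan ring (step 3), then the transient cyclopropane and six-membered ring C (step 7). Rings A, B, D and the chain phenyl are bought.

Key step: step 7

Assumption: the sense of induction of the chiral iridium catalyst in step 9 is taken by analogy with aryl ketone transfer hydrogenation. If it proves opposite, the equally available mirror-image ligand is used. In step 10 both enantiomers of the ligand are available, and the one matched to 17 is chosen.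

**Step 1**
Reactants: 1 4-(benzyloxy)-2-hydroxybenzaldehyde
Product: 2 5-(benzyloxy)-2-(hydroxymethyl)phenol
Conditions: NaBH4, THF/MeOH, 0 °C
Reagents that add atoms: none
Why: Borohydride reduction of an aryl aldehyde is chemoselective and leaves the phenol and the benzyl ether untouched.

**Step 2**
Reactants: 2 5-(benzyloxy)-2-(hydroxymethyl)phenol
Product: 3 [4-(benzyloxy)-2-hydroxybenzyl]triphenylphosphonium bromide
Conditions: PPh3·HBr, MeCN, 60 °C
Reagents that add atoms: triphenylphosphine hydrobromide, [Br-].c1ccc(cc1)[PH+](c1ccccc1)c1ccccc1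
Why: The ortho-hydroxy, para-alkoxy benzylic alcohol ionises under the mild acid and triphenylphosphine captures the cation (phosphonium salt formation), which is the usual entry to the intramolecular Wittig benzofuran synthesis.

**Step 3**
Reactants: 3 [4-(benzyloxy)-2-hydroxybenzyl]triphenylphosphonium bromide; 4 4-(benzyloxy)benzoyl chloride
Product: 6 6-(benzyloxy)-2-[4-(benzyloxy)phenyl]benzofuran, via O-aroyl phosphonium bromide 5 (not isolated)
Conditions: Et3N, toluene, reflux
Reagents that add atoms: 4-(benzyloxy)benzoyl chloride (4), O=C(Cl)c1ccc(OCc2ccccc2)cc1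
Why: O-Acylation of the phenol, ylide formation and intramolecular Wittig olefination of the ester carbonyl close the furan ring with loss of triphenylphosphine oxide, a well-used route to 2-arylbenzofurans.

**Step 4**
Reactants: 6 6-(benzyloxy)-2-[4-(benzyloxy)phenyl]benzofuran
Product: 7 6-(benzyloxy)-2-[4-(benzyloxy)phenyl]-3-bromobenzofuran
Conditions: NBS (1.0 equiv), CH2Cl2, 0 °C, dark
Reagents that add atoms: N-bromosuccinimide, O=C1CCC(=O)N1Br
Why: In this electrophilic aromatic bromination, C3 is the enol-ether β-carbon of the 2-arylbenzofuran and the most nucleophilic position, so one equivalent of NBS should stop there.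

**Step 5**
Reactants: 8 1,3,5-tris(benzyloxy)benzene
Product: 9 2-bromo-1,3,5-tris(benzyloxy)benzene
Conditions: NBS (1.0 equiv), CH2Cl2, −78 → 0 °C
Reagents that add atoms: N-bromosuccinimide, O=C1CCC(=O)N1Br
Why: In this electrophilic aromatic monobromination the three ring CH positions are equivalent, and the first bromine slows a second substitution.

**Step 6**
Reactants: 9 2-bromo-1,3,5-tris(benzyloxy)benzene; 7 6-(benzyloxy)-2-[4-(benzyloxy)phenyl]-3-bromobenzofuran
Product: 12 6-(benzyloxy)-2-[4-(benzyloxy)phenyl]-3-[2,4,6-tris(benzyloxy)phenyl]benzofuran, via aryllithium 10 (not isolated), via arylzinc chloride 11 (not isolated)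
Conditions: 9, n-BuLi, THF, −78 °C; ZnCl2, −78 °C → rt; 7, Pd2(dba)3 (2 mol %), RuPhos (8 mol %), THF, 65 °C
Reagents that add atoms: n-butyllithium, [Li]CCCC (lithium of 10); zinc dichloride, Cl[Zn]Cl (zinc and chlorine of 11)
Why: Fast bromine–lithium exchange avoids the benzylic deprotonation and Wittig rearrangement that direct lithiation of 8 would risk, the arylzinc does not protodemetalate as 2,6-dialkoxyarylboronic acids do, and the Negishi coupling with a bulky dialkylbiarylphosphine is established for heavily ortho-substituted biaryls.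

**Step 7**
Reactants: 12 6-(benzyloxy)-2-[4-(benzyloxy)phenyl]-3-[2,4,6-tris(benzyloxy)phenyl]benzofuran; 13 dichloromethane
Product: 15 7-(benzyloxy)-2-[4-(benzyloxy)phenyl]-4-[2,4,6-tris(benzyloxy)phenyl]chromenylium chloride, via endo-chlorocyclopropane 14 (not isolated)
Conditions: LiTMP (from TMPH and n-BuLi, Et2O/hexane, 0 °C; 6 equiv) added by syringe pump to 12 in CH2Cl2/Et2O, −30 °C; then HCl/Et2O, wash with 1 M aq HCl, precipitate with Et2O/hexane
Reagents that add atoms: dichloromethane (13), ClCCl
Why: Proposed new method: LiTMP should deprotonate the large excess of CH2Cl2 faster than any benzylic or aryl C–H of 12, LiCHCl2 loses LiCl, and the small electrophilic chlorocarbene(oid) adds suprafacially in a [2+1] cheletropic closure to the furan C2=C3 bond, bonding ahead at the unshielded C2 while the 6-benzyloxy group para to C3a carries the charge building at C3, to give cyclopropane 14. In 14 the C–Cl bond ionises in concert with disrotatory 2π-electrocyclic opening of the former C2–C3 fusion bond (Woodward–Hoffmann–DePuy rule), so the bicyclo[3.1.0] unit enlarges to the six-membered ring C and the inserted CH becomes C3 of the allyl cation C2–C3–C4, which is the benzopyrylium of 15; the driving force is the release of cyclopropane strain together with the aromatic stabilisation of the pyrylium ring and donation from O1 and ring B. The closest known reaction types are the Ciamician–Dennstedt-type chlorocarbene expansions of indoles to quinolines and of indenes to naphthalenes and the dihalocarbene expansion of benzofuran to 3-halochromenes; monochlorocarbene insertion into a 2,3-diarylbenzofuran to give a flavylium salt has not been shown. No stereocentre remains in 15; in transient 14 the cis ring fusion follows from the concerted syn addition, and chlorine is expected endo (cis to O1 and C3a, as the concerted opening requires) because the opposite face of the new three-membered ring is filled by rings B and D. The step needs site selectivity for C2=C3 over five alkoxyarene rings, which the higher nucleophilicity of a non-benzenoid enol-ether double bond should secure, and it needs the cation to survive, which is secured by slow base addition at a temperature where LiCHCl2 collapses at once (so no carbon nucleophile builds up) and by the HCl work-up, which returns reversible adducts at C2 to the cation.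

**Step 8**
Reactants: 15 7-(benzyloxy)-2-[4-(benzyloxy)phenyl]-4-[2,4,6-tris(benzyloxy)phenyl]chromenylium chloride
Product: 16 7-(benzyloxy)-2-[4-(benzyloxy)phenyl]-4-[2,4,6-tris(benzyloxy)phenyl]chromenylium tetrafluoroborate
Conditions: NaBF4 (sat. aq, pH 1 with HBF4), CH2Cl2, rt; crystallise from CH2Cl2/Et2O
Reagents that add atoms: sodium tetrafluoroborate, [Na+].F[B-](F)(F)F
Why: Salt metathesis gives a crystallisable salt that can be freed from neutral carbene by-products, and its non-coordinating anion does not occupy the iridium site in the next step.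

**Step 9**
Reactants: 16 7-(benzyloxy)-2-[4-(benzyloxy)phenyl]-4-[2,4,6-tris(benzyloxy)phenyl]chromenylium tetrafluoroborate
Product: 17 (2R)-7-(benzyloxy)-2-[4-(benzyloxy)phenyl]-4-[2,4,6-tris(benzyloxy)phenyl]-2H-chromene
Conditions: [Cp*IrCl((R,R)-TsDPEN)] (2 mol %), HCO2H/Et3N (5:2), CH2Cl2, −10 °C, dark
Reagents that add atoms: none
Why: Proposed new method: decarboxylation of the iridium formate gives the neutral 18-electron hydride Cp*IrH((R,R)-TsDPEN), which should pass hydride in an outer-sphere ionic step to C2 of the cation, because C4 is walled in on both faces by the two ortho benzyloxy groups of the orthogonal ring D while the coplanar ring B leaves C2 open, and the chiral pocket (Cp*/ring B CH–π contact, N–H···F–BF3 anion bridge) differentiates the enantiotopic faces to set C2 as R; the closest known reaction types are the asymmetric (transfer) hydrogenation of cyclic iminium, quinolinium and isochromenylium ions with metal–TsDPEN catalysts and the chiral phosphate/Hantzsch ester reduction of 2,4-diaryl-1-benzopyrylium ions.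

**Step 10**
Reactants: 17 (2R)-7-(benzyloxy)-2-[4-(benzyloxy)phenyl]-4-[2,4,6-tris(benzyloxy)phenyl]-2H-chromene
Product: 18 (2R,4R)-7-(benzyloxy)-2-[4-(benzyloxy)phenyl]-4-[2,4,6-tris(benzyloxy)phenyl]chroman (2,4-cis)
Conditions: [Ir(cod)(tBu-PHOX)]BArF (2 mol %, matched enantiomer), H2 (50 bar), CH2Cl2, rt, dark
Reagents that add atoms: none
Why: This is an iridium N,P-catalysed asymmetric hydrogenation of a trisubstituted 4-aryl-2H-chromene, a known substrate class, in which syn delivery of H2 to the face of C3=C4 opposite ring B puts the new C4–H trans to ring B and hence ring D cis to it (4R), the matched ligand enantiomer reinforces this substrate bias, and the homogeneous catalyst leaves the five benzyl ethers alone.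

**Step 11**
Reactants: 19 9-phenylnonanoic acid
Product: 20 9-phenylnonanoyl chloride
Conditions: (COCl)2, DMF (cat.), CH2Cl2, 0 °C → rt
Reagents that add atoms: oxalyl chloride, O=C(Cl)C(=O)Cl
Why: Acid chloride formation with oxalyl chloride and catalytic DMF is standard and gives only gaseous by-products.

**Step 12**
Reactants: 18 (2R,4R)-7-(benzyloxy)-2-[4-(benzyloxy)phenyl]-4-[2,4,6-tris(benzyloxy)phenyl]chroman; 20 9-phenylnonanoyl chloride
Product: 22 1-{2,4,6-tris(benzyloxy)-3-[(2R,4R)-7-(benzyloxy)-2-[4-(benzyloxy)phenyl]chroman-4-yl]phenyl}-9-phenylnonan-1-one, via acyl triflate 21 (not isolated)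
Conditions: AgOTf, 2,6-di-tert-butyl-4-methylpyridine, CH2Cl2, −78 → −30 °C
Reagents that add atoms: 9-phenylnonanoyl chloride (20), ClC(=O)CCCCCCCCc1ccccc1; silver trifluoromethanesulfonate, [Ag+].[O-]S(=O)(=O)C(F)(F)F (triflate of 21)
Why: In this Friedel–Crafts acylation through the mixed carboxylic–triflic anhydride, ring D is the only ring with three mutually meta oxygen donors and its two free CH positions are equivalent by rotation about the C4–aryl bond, while the hindered pyridine takes up the triflic acid so that the acid-labile C4–ring D and C2–O1 bonds, and with them both stereocentres, are not put at risk.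

**Step 13**
Reactants: 22 1-{2,4,6-tris(benzyloxy)-3-[(2R,4R)-7-(benzyloxy)-2-[4-(benzyloxy)phenyl]chroman-4-yl]phenyl}-9-phenylnonan-1-one
Product: 23 1-{2,4,6-trihydroxy-3-[(2R,4R)-7-hydroxy-2-(4-hydroxyphenyl)chroman-4-yl]phenyl}-9-phenylnonan-1-one (CNP0175574.1)
Conditions: H2 (1 atm), Pd(OH)2/C, THF/MeOH, rt, stopped after uptake of five equivalents
Reagents that add atoms: none
Why: Catalytic hydrogenolysis of aryl benzyl ethers under neutral conditions is routine on flavans and acylphloroglucinols, and it should spare the cyclic C2–O1 bond, the hindered hydrogen-bonded ketone and both stereocentres.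

**Compound list**
1 | 4-(benzyloxy)-2-hydroxybenzaldehyde | O=Cc1ccc(OCc2ccccc2)cc1O | starting material
2 | 5-(benzyloxy)-2-(hydroxymethyl)phenol | OCc1ccc(OCc2ccccc2)cc1O | intermediate
3 | [4-(benzyloxy)-2-hydroxybenzyl]triphenylphosphonium bromide | [Br-].Oc1cc(OCc2ccccc2)ccc1C[P+](c1ccccc1)(c1ccccc1)c1ccccc1 | intermediate
4 | 4-(benzyloxy)benzoyl chloride | O=C(Cl)c1ccc(OCc2ccccc2)cc1 | starting material
5 | [4-(benzyloxy)-2-{[4-(benzyloxy)benzoyl]oxy}benzyl]triphenylphosphonium bromide | [Br-].O=C(Oc1cc(OCc2ccccc2)ccc1C[P+](c1ccccc1)(c1ccccc1)c1ccccc1)c1ccc(OCc2ccccc2)cc1 | intermediate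
6 | 6-(benzyloxy)-2-[4-(benzyloxy)phenyl]benzofuran | C(c1ccccc1)Oc1ccc(-c2cc3ccc(OCc4ccccc4)cc3o2)cc1 | intermediate
7 | 6-(benzyloxy)-2-[4-(benzyloxy)phenyl]-3-bromobenzofuran | C(c1ccccc1)Oc1ccc(-c2oc3cc(OCc4ccccc4)ccc3c2Br)cc1 | intermediate
8 | 1,3,5-tris(benzyloxy)benzene | c1ccc(COc2cc(OCc3ccccc3)cc(OCc3ccccc3)c2)cc1 | starting material
9 | 2-bromo-1,3,5-tris(benzyloxy)benzene | Brc1c(OCc2ccccc2)cc(OCc2ccccc2)cc1OCc1ccccc1 | intermediate
10 | [2,4,6-tris(benzyloxy)phenyl]lithium | [Li]c1c(OCc2ccccc2)cc(OCc2ccccc2)cc1OCc1ccccc1 | intermediate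
11 | [2,4,6-tris(benzyloxy)phenyl]zinc chloride | Cl[Zn]c1c(OCc2ccccc2)cc(OCc2ccccc2)cc1OCc1ccccc1 | intermediate
12 | 6-(benzyloxy)-2-[4-(benzyloxy)phenyl]-3-[2,4,6-tris(benzyloxy)phenyl]benzofuran | C(c1ccccc1)Oc1ccc(-c2oc3cc(OCc4ccccc4)ccc3c2-c2c(OCc3ccccc3)cc(OCc3ccccc3)cc2OCc2ccccc2)cc1 | intermediate
13 | dichloromethane | ClCCl | starting material
14 | rac-endo-4-(benzyloxy)-1a-[4-(benzyloxy)phenyl]-1-chloro-6b-[2,4,6-tris(benzyloxy)phenyl]-1a,6b-dihydro-1H-cyclopropa[b]benzofuran (Cl cis to the ring O and C6a; one enantiomer drawn) | Cl[C@H]1[C@@]2(c3ccc(OCc4ccccc4)cc3)Oc3cc(OCc4ccccc4)ccc3[C@@]12c1c(OCc2ccccc2)cc(OCc2ccccc2)cc1OCc1ccccc1 | intermediate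
15 | 7-(benzyloxy)-2-[4-(benzyloxy)phenyl]-4-[2,4,6-tris(benzyloxy)phenyl]chromenylium chloride | [Cl-].C(c1ccccc1)Oc1ccc(-c2cc(-c3c(OCc4ccccc4)cc(OCc4ccccc4)cc3OCc3ccccc3)c3ccc(OCc4ccccc4)cc3[o+]2)cc1 | intermediate
16 | 7-(benzyloxy)-2-[4-(benzyloxy)phenyl]-4-[2,4,6-tris(benzyloxy)phenyl]chromenylium tetrafluoroborate | F[B-](F)(F)F.C(c1ccccc1)Oc1ccc(-c2cc(-c3c(OCc4ccccc4)cc(OCc4ccccc4)cc3OCc3ccccc3)c3ccc(OCc4ccccc4)cc3[o+]2)cc1 | intermediate
17 | (2R)-7-(benzyloxy)-2-[4-(benzyloxy)phenyl]-4-[2,4,6-tris(benzyloxy)phenyl]-2H-chromene | C1(c2c(OCc3ccccc3)cc(OCc3ccccc3)cc2OCc2ccccc2)=C[C@H](c2ccc(OCc3ccccc3)cc2)Oc2cc(OCc3ccccc3)ccc12 | intermediate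
18 | (2R,4R)-7-(benzyloxy)-2-[4-(benzyloxy)phenyl]-4-[2,4,6-tris(benzyloxy)phenyl]chroman | c1c(OCc2ccccc2)cc(OCc2ccccc2)c([C@@H]2C[C@H](c3ccc(OCc4ccccc4)cc3)Oc3cc(OCc4ccccc4)ccc32)c1OCc1ccccc1 | intermediate
19 | 9-phenylnonanoic acid | OC(=O)CCCCCCCCc1ccccc1 | starting material
20 | 9-phenylnonanoyl chloride | ClC(=O)CCCCCCCCc1ccccc1 | intermediate
21 | 9-phenylnonanoyl trifluoromethanesulfonate | O=C(CCCCCCCCc1ccccc1)OS(=O)(=O)C(F)(F)F | intermediate
22 | 1-{2,4,6-tris(benzyloxy)-3-[(2R,4R)-7-(benzyloxy)-2-[4-(benzyloxy)phenyl]chroman-4-yl]phenyl}-9-phenylnonan-1-one | O=C(CCCCCCCCc1ccccc1)c1c(OCc2ccccc2)cc(OCc2ccccc2)c([C@@H]2C[C@H](c3ccc(OCc4ccccc4)cc3)Oc3cc(OCc4ccccc4)ccc32)c1OCc1ccccc1 | intermediate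
23 | 1-{2,4,6-trihydroxy-3-[(2R,4R)-7-hydroxy-2-(4-hydroxyphenyl)chroman-4-yl]phenyl}-9-phenylnonan-1-one | O=C(CCCCCCCCc1ccccc1)c1c(O)cc(O)c([C@@H]2C[C@H](c3ccc(O)cc3)Oc3cc(O)ccc32)c1O | target

Total step count: 13. Longest linear sequence: 11 (steps 1, 2, 3, 4, 6, 7, 8, 9, 10, 12, 13).

**Steps most likely to fail**

**Step 7 (proposed new method).**
- The ortho benzyloxy groups of ring D shield C3 on both faces. Cyclopropanation may therefore be slower than self-condensation of the carbenoid or than its addition to the alkoxyarene rings.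
- Chlorine may end up exo, which blocks the concerted opening.
- The cation may be alkylated irreversibly by the carbenoid.
- The fallback gives up the ring expansion and uses known chemistry. It sets out from 9 and comes back at 16. Purchased 7,4'-dihydroxyflavone F1 is benzylated (BnBr, K2CO3, DMF) to 7-(benzyloxy)-2-[4-(benzyloxy)phenyl]-4H-chromen-4-one F2. Aryllithium 10, made from 9 as in step 6, adds to the C4 carbonyl (THF, −78 °C, NH4Cl work-up) to give 7-(benzyloxy)-2-[4-(benzyloxy)phenyl]-4-[2,4,6-tris(benzyloxy)phenyl]-4H-chromen-4-ol F3. HBF4·OEt2 in Et2O then removes water and precipitates 16. This is the classical organometal addition and acid dehydration route from flavones to 4-substituted flavylium salts.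

**Step 9 (proposed new method).**
- The two faces of the flat cation may be poorly differentiated.
- Some hydride may reach C4.
- The C2 centre may erode through degenerate hydride exchange between product and unreacted cation, or through light-induced electrocyclic ring opening.
- The fallback replaces asymmetric catalysis by resolution. It sets out from 16 and comes back at 18. NaBH4 in THF/MeCN at 0 °C gives racemic 7-(benzyloxy)-2-[4-(benzyloxy)phenyl]-4-[2,4,6-tris(benzyloxy)phenyl]-2H-chromene F4. Hydrogenation with achiral [Ir(cod)(PCy3)(py)]BArF (H2, 50 bar, CH2Cl2) gives racemic 2,4-cis-7-(benzyloxy)-2-[4-(benzyloxy)phenyl]-4-[2,4,6-tris(benzyloxy)phenyl]chroman F5. Preparative chromatography on a chiral stationary phase then delivers 18.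

**Step 10.**
- The alkene may fail to bind to iridium because the ortho benzyloxy groups flank C4.
- The acidic iridium hydrides may protonate C3 and start hydride scrambling.
- The remote C2 substituent may give poor facial selectivity.
- The fallback delivers hydrogen to C4 with a much smaller reagent and removes the extra heteroatom afterwards. It sets out from 17 and comes back at 18. BH3·SMe2 (THF, 0 °C → rt) adds syn, anti to ring B, with boron on C3, as is known for alkenes carrying a 2,4,6-trialkoxyphenyl group. This gives [(2R,3R,4R)-configured] chroman-3-ylborane F6. H2O2/NaOH oxidises it with retention to (2S,3R,4R)-7-(benzyloxy)-2-[4-(benzyloxy)phenyl]-4-[2,4,6-tris(benzyloxy)phenyl]chroman-3-ol F7. 1,1'-Thiocarbonyldiimidazole (DMAP, toluene, 80 °C) gives the O-(imidazol-1-ylthiocarbonyl) derivative F8. Barton–McCombie deoxygenation (Bu3SnH, AIBN, toluene, 90 °C) then gives 18.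

**Further compounds**
F1 | step 7 | 7,4'-dihydroxyflavone (purchased) | O=c1cc(-c2ccc(O)cc2)oc2cc(O)ccc12
F2 | step 7 | 7-(benzyloxy)-2-[4-(benzyloxy)phenyl]-4H-chromen-4-one | O=c1cc(-c2ccc(OCc3ccccc3)cc2)oc2cc(OCc3ccccc3)ccc12
F3 | step 7 | 7-(benzyloxy)-2-[4-(benzyloxy)phenyl]-4-[2,4,6-tris(benzyloxy)phenyl]-4H-chromen-4-ol (racemic) | OC1(c2c(OCc3ccccc3)cc(OCc3ccccc3)cc2OCc2ccccc2)C=C(c2ccc(OCc3ccccc3)cc2)Oc2cc(OCc3ccccc3)ccc12
F4 | step 9 | racemic 7-(benzyloxy)-2-[4-(benzyloxy)phenyl]-4-[2,4,6-tris(benzyloxy)phenyl]-2H-chromene | C1(c2c(OCc3ccccc3)cc(OCc3ccccc3)cc2OCc2ccccc2)=CC(c2ccc(OCc3ccccc3)cc2)Oc2cc(OCc3ccccc3)ccc12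
F5 | step 9 | racemic 2,4-cis-7-(benzyloxy)-2-[4-(benzyloxy)phenyl]-4-[2,4,6-tris(benzyloxy)phenyl]chroman (both enantiomers written) | c1c(OCc2ccccc2)cc(OCc2ccccc2)c([C@@H]2C[C@H](c3ccc(OCc4ccccc4)cc3)Oc3cc(OCc4ccccc4)ccc32)c1OCc1ccccc1.c1c(OCc2ccccc2)cc(OCc2ccccc2)c([C@H]2C[C@@H](c3ccc(OCc4ccccc4)cc3)Oc3cc(OCc4ccccc4)ccc32)c1OCc1ccccc1
F6 | step 10 | {7-(benzyloxy)-2-[4-(benzyloxy)phenyl]-4-[2,4,6-tris(benzyloxy)phenyl]chroman-3-yl}borane, boron trans to rings B and D | c1c(OCc2ccccc2)cc(OCc2ccccc2)c([C@@H]2[C@@H](B)[C@H](c3ccc(OCc4ccccc4)cc3)Oc3cc(OCc4ccccc4)ccc32)c1OCc1ccccc1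
F7 | step 10 | (2S,3R,4R)-7-(benzyloxy)-2-[4-(benzyloxy)phenyl]-4-[2,4,6-tris(benzyloxy)phenyl]chroman-3-ol | c1c(OCc2ccccc2)cc(OCc2ccccc2)c([C@@H]2[C@@H](O)[C@H](c3ccc(OCc4ccccc4)cc3)Oc3cc(OCc4ccccc4)ccc32)c1OCc1ccccc1
F8 | step 10 | O-{(2S,3R,4R)-7-(benzyloxy)-2-[4-(benzyloxy)phenyl]-4-[2,4,6-tris(benzyloxy)phenyl]chroman-3-yl} 1H-imidazole-1-carbothioate | c1c(OCc2ccccc2)cc(OCc2ccccc2)c([C@@H]2[C@@H](OC(=S)n3ccnc3)[C@H](c3ccc(OCc4ccccc4)cc3)Oc3cc(OCc4ccccc4)ccc32)c1OCc1ccccc1
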